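**Retrosynthetic overview**
1. Target 33 ← desilylation, angeloylation and 1,2-reduction ← 8-oxo macrocycle 28 (rings: lactone ring B already present, ten-membered ring A closed last).
2. Key disconnection C7–C8: 28 ← seco selenoester 27 by 10-exo acyl-radical addition to the butenolide with loss of PhSO2• (closes ring A, creates C7 and the exo-methylene in one step).
3. 27 ← C3–C4 disconnection (Ni/Cr alkenylation) into West iodide 11 and East aldehyde acid 22.
4. 11 ← ring-closing metathesis (ring B) ← Z-iodide 7 (trans-hydroalumination/iodination) ← asymmetric alkynylation of crotonaldehyde with 2.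
5. 22 ← anti-carbomagnesiation/carboxylation of (S)-hex-5-en-1-yn-3-ol 16 ← asymmetric allylboration of 12.

Assumption (numbering): germacrane locants are used throughout: lactone C12(=O)–O on C6, C7 bears C11(=C13H2), angelate on C8, C9=C10 (C14 methyl), free hydroxyl on C1, C2 methylene, acetate on C3, C4(=C5) bears C15H2OH.

**Step 1**
Reactants: 1 prop-2-yn-1-ol
Product: 2 tert-butyldimethyl(prop-2-yn-1-yloxy)silane
Conditions: TBSCl, imidazole, CH2Cl2, 0 °C to rt
Reagents that add atoms: tert-butyldimethylsilyl chloride (CC(C)(C)[Si](C)(C)Cl)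
Why: Standard imidazole-promoted silyl ether formation on a primary alcohol, protecting the future O15 for the whole route; no stereocentre is formed.

**Step 2**
Reactants: 2 tert-butyldimethyl(prop-2-yn-1-yloxy)silane; 3 (E)-but-2-enal
Product: 5 (4R,5E)-1-(tert-butyldimethylsilyloxy)hept-5-en-2-yn-4-ol, via alkynyl(methyl)zinc 4 (not isolated)
Conditions: 2 (2.8 equiv), Me2Zn, (S,S)-ProPhenol (10 mol%), Ph3P=O (20 mol%), toluene, 0 °C; then 3, 4 °C
Reagents that add atoms: none
Why: Trost zinc–ProPhenol asymmetric alkynylation adds the alkynylzinc 1,2 to the enal, the ligand antipode being chosen for Si-face attack so that the carbinol (4R in 5, the future C6) is set directly; the antipode sense should be confirmed on a model, the other ligand enantiomer being equally available.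

**Step 3**
Reactants: 5 (4R,5E)-1-(tert-butyldimethylsilyloxy)hept-5-en-2-yn-4-ol
Product: 7 (2Z,4R,5E)-1-(tert-butyldimethylsilyloxy)-2-iodohepta-2,5-dien-4-ol, via cyclic alkenylaluminate 6 (not isolated)
Conditions: NaAlH2(OCH2CH2OMe)2, THF, 0 °C; then I2, −78 to 0 °C
Reagents that add atoms: iodine (II)
Why: Hydroxyl-directed trans-hydroalumination of the propargylic alcohol puts aluminium on the distal alkyne carbon, and iodinolysis with retention gives the Z-iodoalkene (future C4=C5) without touching the carbinol or the propenyl group.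

**Step 4**
Reactants: 8 2-(bromomethyl)prop-2-enoic acid
Product: 9 2-[(phenylsulfonyl)methyl]prop-2-enoic acid
Conditions: PhSO2Na (2 equiv), MeOH, 65 °C; acidify
Reagents that add atoms: sodium benzenesulfinate ([Na+].[O-]S(=O)c1ccccc1)
Why: SN2 S-alkylation of sulfinate by the activated allylic bromide installs the allyl sulfone that later serves as the radical leaving group; no stereocentre.

**Step 5**
Reactants: 7 (2Z,4R,5E)-1-(tert-butyldimethylsilyloxy)-2-iodohepta-2,5-dien-4-ol; 9 2-[(phenylsulfonyl)methyl]prop-2-enoic acid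
Product: 10 (2Z,4R,5E)-1-(tert-butyldimethylsilyloxy)-2-iodohepta-2,5-dien-4-yl 2-[(phenylsulfonyl)methyl]prop-2-enoate
Conditions: DCC, DMAP (5 mol%), CH2Cl2, 0 °C
Reagents that add atoms: none
Why: Steglich esterification acylates the secondary alcohol with retention at the carbinol, the low temperature and catalytic base avoiding isomerisation of the allyl sulfone.

**Step 6**
Reactants: 10 (2Z,4R,5E)-1-(tert-butyldimethylsilyloxy)-2-iodohepta-2,5-dien-4-yl 2-[(phenylsulfonyl)methyl]prop-2-enoate
Product: 11 (5R)-5-[(Z)-3-(tert-butyldimethylsilyloxy)-2-iodoprop-1-enyl]-3-[(phenylsulfonyl)methyl]furan-2(5H)-one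
Conditions: second-generation Grubbs catalyst RuCl2(=CHPh)(H2IMes)(PCy3) (10 mol%), toluene, 80 °C, 0.01 M
Reagents that add atoms: none
Why: Ring-closing metathesis between the propenyl group and the 1,1-disubstituted acrylate closes the butenolide (ring B) with loss of propene, the hindered trisubstituted iodoalkene staying inert and the stereocentre untouched.

**Step 7**
Reactants: 12 3-(trimethylsilyl)prop-2-ynal; 13 allylmagnesium bromide
Product: 16 (S)-hex-5-en-1-yn-3-ol, via B-allyldiisopinocampheylborane 14 (not isolated), via borinate ester 15 (not isolated)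
Conditions: (−)-Ipc2BOMe, 13, Et2O, 0 °C; then 12, −78 °C; then NaOH, H2O2, MeOH, rt
Reagents that add atoms: none
Why: Brown asymmetric allylboration goes through a chair Zimmerman–Traxler transition state in which the isopinocampheyl groups enforce Si-face addition, setting the S carbinol (future C1), and the basic methanolic peroxide work-up frees the alcohol and cleaves the alkynyl silane.

**Step 8**
Reactants: 16 (S)-hex-5-en-1-yn-3-ol
Product: 20 (2Z,4S)-4-(tert-butyldimethylsilyloxy)-3-methylhepta-2,6-dienoic acid, via alkenylmagnesium alkoxide 17 (not isolated), via magnesium carboxylate 18 (not isolated), via bis-silyl derivative 19 (not isolated)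
Conditions: MeMgBr (3.5 equiv), CuI (15 mol%), THF, 0 °C to reflux; CO2, 0 °C; TBSOTf (3 equiv), 0 °C; then K2CO3 (cat.), MeOH/H2O, work-up at pH 4
Reagents that add atoms: methylmagnesium bromide (C[Mg]Br); carbon dioxide (O=C=O); tert-butyldimethylsilyl triflate (CC(C)(C)[Si](C)(C)OS(=O)(=O)C(F)(F)F)
Why: Copper-catalysed anti-carbomagnesiation of the propargylic alkoxide (Duboudin–Jousseaume reaction) puts the methyl on the internal carbon and magnesium cis to the carbinol, so carboxylation fixes the Z-trisubstituted alkene (future C9=C10), and silylating the alkoxide before acidification prevents closure to the butenolide; the carbinol is unaffected.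

**Step 9**
Reactants: 20 (2Z,4S)-4-(tert-butyldimethylsilyloxy)-3-methylhepta-2,6-dienoic acid
Product: 22 (2Z,4S)-4-(tert-butyldimethylsilyloxy)-3-methyl-6-oxohex-2-enoic acid, via vicinal diol 21 (not isolated)
Conditions: OsO4 (2 mol%), NaIO4 (4 equiv), 2,6-lutidine, dioxane/H2O, rt
Reagents that add atoms: osmium tetroxide (O=[Os](=O)(=O)=O); sodium periodate ([Na+].[O-]I(=O)(=O)=O); water (O)
Why: Lemieux–Johnson oxidation cleaves only the electron-rich terminal alkene, the conjugated trisubstituted alkene being deactivated, and the stereocentre is retained.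

**Step 10**
Reactants: 11 (5R)-5-[(Z)-3-(tert-butyldimethylsilyloxy)-2-iodoprop-1-enyl]-3-[(phenylsulfonyl)methyl]furan-2(5H)-one; 22 (2Z,4S)-4-(tert-butyldimethylsilyloxy)-3-methyl-6-oxohex-2-enoic acid
Product: 24 (1S,3S,6S)-3-hydroxy-13-(phenylsulfonyl)-1,15-bis(tert-butyldimethylsilyloxy)-7,8-secogermacra-4Z,7(11),9Z-trien-12,6-olid-8-oic acid, via trimethylsilyl ester 23 (not isolated)
Conditions: 22, BSA, THF, rt; then 11 (1.3 equiv), CrCl2 (4 equiv), NiCl2 (2 mol%), enantiopure Kishi oxazoline–sulfonamide ligand, Et3N, THF, rt; aqueous work-up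
Reagents that add atoms: none
Why: Nozaki–Hiyama–Kishi alkenylation in which nickel inserts into the C–I bond with retention of the Z geometry, transmetallation gives the alkenylchromium species and the chiral sulfonamide ligand on chromium directs addition to one face of the aldehyde (whose own 1,3-anti bias is weak), the acid being masked in situ as its silyl ester; the ligand antipode that gives 24 as drawn should be fixed on a model.

**Step 11**
Reactants: 24 (1S,3S,6S)-3-hydroxy seco acid
Product: 26 (1S,3S,6S)-3-acetoxy-13-(phenylsulfonyl)-1,15-bis(tert-butyldimethylsilyloxy)-7,8-secogermacra-4Z,7(11),9Z-trien-12,6-olid-8-oic acid, via mixed acetic anhydride 25 (not isolated)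
Conditions: Ac2O, pyridine, DMAP (cat.), CH2Cl2, 0 °C; then H2O, THF, rt
Reagents that add atoms: acetic anhydride (CC(=O)OC(C)=O)
Why: DMAP-catalysed acetylation of the allylic alcohol proceeds with retention at C3, and the mixed anhydride formed at the acid is hydrolysed on aqueous stirring.

**Step 12**
Reactants: 26 (1S,3S,6S)-3-acetoxy seco acid
Product: 27 Se-phenyl (1S,3S,6S)-3-acetoxy-13-(phenylsulfonyl)-1,15-bis(tert-butyldimethylsilyloxy)-7,8-secogermacra-4Z,7(11),9Z-trien-12,6-olide-8-selenoate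
Conditions: N-(phenylseleno)phthalimide, Bu3P, CH2Cl2, −20 to 0 °C
Reagents that add atoms: N-(phenylseleno)phthalimide (O=C1c2ccccc2C(=O)N1[Se]c1ccccc1)
Why: Grieco–Nicolaou selenoesterification through the acyloxyphosphonium salt converts the acid into the acyl radical precursor under neutral conditions that spare the Z-alkenes, silyl ethers, acetate and allyl sulfone; no stereocentre changes.

**Step 13**
Reactants: 27 Se-phenyl seco selenoester
Product: 28 (1S,3S,6S,7R)-3-acetoxy-8-oxo-1,15-bis(tert-butyldimethylsilyloxy)germacra-4Z,9Z,11(13)-trien-12,6-olide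
Conditions: (Bu3Sn)2 (1.5 equiv), hν (sunlamp), benzene, 80 °C, 2 mM
Reagents that add atoms: none
Why: Proposed new method: Bu3Sn• from the distannane abstracts PhSe to give the σ-type Z-enoyl radical, which the two Z-alkenes hold near the lactone so that it adds 10-exo to the electron-poor β-carbon C7 of the butenolide on the face opposite the C6–C5 bond (trans H6/H7, the less strained trans-fused bicycle), after which the α-lactonyl radical expels PhSO2• to unveil the exo-methylene and PhSO2• regenerates Bu3Sn• from the distannane (no hydride donor, so the acyl radical is not reduced); the closest known chemistry is acyl-radical macrocyclisation of selenoesters onto acrylates combined with tin-mediated radical allylation by allyl sulfones (SH2′).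

**Step 14**
Reactants: 28 8-oxo macrocycle
Product: 29 (1S,3S,6S,7S,8R)-3-acetoxy-8-hydroxy-1,15-bis(tert-butyldimethylsilyloxy)germacra-4Z,9Z,11(13)-trien-12,6-olide
Conditions: NaBH4, CeCl3·7H2O, MeOH/THF, −78 °C
Reagents that add atoms: none
Why: Luche reduction gives 1,2-reduction of the enone without touching the exo-methylene lactone at −78 °C, hydride arriving on the outer face of the ring-held carbonyl anti to the C7–C11 bond (Felkin–Anh) to set 8R; this facial preference is a prediction, not an established result.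

**Step 15**
Reactants: 29 8-hydroxy macrocycle; 30 (Z)-2-methylbut-2-enoic acid (angelic acid)
Product: 32 (1S,3S,6S,7S,8R)-3-acetoxy-8-angeloyloxy-1,15-bis(tert-butyldimethylsilyloxy)germacra-4Z,9Z,11(13)-trien-12,6-olide, via mixed trichlorobenzoic anhydride 31 (not isolated)
Conditions: 30, 2,4,6-Cl3C6H2COCl, Et3N, toluene, rt; then 29, 80 °C (no DMAP)
Reagents that add atoms: none
Why: Yamaguchi-type esterification through the mixed anhydride without DMAP acylates the hindered allylic alcohol at the less hindered angeloyl carbonyl with retention at C8 and without Z to E isomerisation to the tiglate.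

**Step 16**
Reactants: 32 bis-silyl angelate
Product: 33 (1S,3S,6S,7S,8R)-3-acetoxy-8-angeloyloxy-1,15-dihydroxygermacra-4Z,9Z,11(13)-trien-12,6-olide (CNP0153210.4)
Conditions: HF·pyridine, pyridine, THF, 0 °C to rt
Reagents that add atoms: none
Why: Buffered fluoride desilylation removes both silyl ethers under mildly acidic conditions that avoid acyl migration and lactone opening; no stereocentre is touched.

**Compound list**
1 | prop-2-yn-1-ol | C#CCO | starting material
2 | tert-butyldimethyl(prop-2-yn-1-yloxy)silane | C#CCO[Si](C)(C)C(C)(C)C | intermediate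
3 | (E)-but-2-enal | C/C=C/C=O | starting material
4 | methyl[3-(tert-butyldimethylsilyloxy)prop-1-ynyl]zinc | C[Zn]C#CCO[Si](C)(C)C(C)(C)C | intermediate
5 | (4R,5E)-1-(tert-butyldimethylsilyloxy)hept-5-en-2-yn-4-ol | O[C@@H](C#CCO[Si](C)(C)C(C)(C)C)/C=C/C | intermediate
6 | cyclic sodium alkoxy(alkenyl)bis(2-methoxyethoxy)aluminate from trans-hydroalumination of 5 | [Na+].COCCO[Al-]1(OCCOC)O[C@H](/C=C/C)C=C1CO[Si](C)(C)C(C)(C)C | intermediate
7 | (2Z,4R,5E)-1-(tert-butyldimethylsilyloxy)-2-iodohepta-2,5-dien-4-ol | O[C@@H](/C=C(/CO[Si](C)(C)C(C)(C)C)I)/C=C/C | intermediate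
8 | 2-(bromomethyl)prop-2-enoic acid | C=C(CBr)C(=O)O | starting material
9 | 2-[(phenylsulfonyl)methyl]prop-2-enoic acid | C=C(CS(=O)(=O)c1ccccc1)C(=O)O | intermediate
10 | (2Z,4R,5E)-1-(tert-butyldimethylsilyloxy)-2-iodohepta-2,5-dien-4-yl 2-[(phenylsulfonyl)methyl]prop-2-enoate | C=C(CS(=O)(=O)c1ccccc1)C(=O)O[C@@H](/C=C(/CO[Si](C)(C)C(C)(C)C)I)/C=C/C | intermediate
11 | (5R)-5-[(Z)-3-(tert-butyldimethylsilyloxy)-2-iodoprop-1-enyl]-3-[(phenylsulfonyl)methyl]furan-2(5H)-one | O=C1O[C@@H](/C=C(/CO[Si](C)(C)C(C)(C)C)I)C=C1CS(=O)(=O)c1ccccc1 | intermediate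
12 | 3-(trimethylsilyl)prop-2-ynal | O=CC#C[Si](C)(C)C | starting material
13 | allylmagnesium bromide | C=CC[Mg]Br | starting material
14 | (−)-B-allyldiisopinocampheylborane | C=CCB([C@@H]1C[C@@H]2C[C@H]([C@H]1C)C2(C)C)[C@@H]1C[C@@H]2C[C@H]([C@H]1C)C2(C)C | intermediate
15 | diisopinocampheylborinate of (S)-1-(trimethylsilyl)hex-5-en-1-yn-3-ol | C=CC[C@H](OB([C@@H]1C[C@@H]2C[C@H]([C@H]1C)C2(C)C)[C@@H]1C[C@@H]2C[C@H]([C@H]1C)C2(C)C)C#C[Si](C)(C)C | intermediate
16 | (S)-hex-5-en-1-yn-3-ol | C=CC[C@H](O)C#C | intermediate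
17 | bromomagnesium (1Z,3S)-1-(bromomagnesio)-2-methylhexa-1,5-dien-3-olate | C=CC[C@H](O[Mg]Br)/C(C)=C\[Mg]Br | intermediate
18 | bis(bromomagnesium) salt of (2Z,4S)-4-hydroxy-3-methylhepta-2,6-dienoic acid | C=CC[C@H](O[Mg]Br)/C(C)=C\C(=O)O[Mg]Br | intermediate
19 | tert-butyldimethylsilyl (2Z,4S)-4-(tert-butyldimethylsilyloxy)-3-methylhepta-2,6-dienoate | C=CC[C@H](O[Si](C)(C)C(C)(C)C)/C(C)=C\C(=O)O[Si](C)(C)C(C)(C)C | intermediate
20 | (2Z,4S)-4-(tert-butyldimethylsilyloxy)-3-methylhepta-2,6-dienoic acid | C=CC[C@H](O[Si](C)(C)C(C)(C)C)/C(C)=C\C(=O)O | intermediate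
21 | (2Z,4S)-4-(tert-butyldimethylsilyloxy)-6,7-dihydroxy-3-methylhept-2-enoic acid (C6 epimers) | OCC(O)C[C@H](O[Si](C)(C)C(C)(C)C)/C(C)=C\C(=O)O | intermediate
22 | (2Z,4S)-4-(tert-butyldimethylsilyloxy)-3-methyl-6-oxohex-2-enoic acid | O=CC[C@H](O[Si](C)(C)C(C)(C)C)/C(C)=C\C(=O)O | intermediate
23 | trimethylsilyl (2Z,4S)-4-(tert-butyldimethylsilyloxy)-3-methyl-6-oxohex-2-enoate | O=CC[C@H](O[Si](C)(C)C(C)(C)C)/C(C)=C\C(=O)O[Si](C)(C)C | intermediate
24 | (1S,3S,6S)-3-hydroxy-13-(phenylsulfonyl)-1,15-bis(tert-butyldimethylsilyloxy)-7,8-secogermacra-4Z,7(11),9Z-trien-12,6-olid-8-oic acid | O=C1O[C@@H](/C=C(/CO[Si](C)(C)C(C)(C)C)[C@@H](O)C[C@H](O[Si](C)(C)C(C)(C)C)/C(C)=C\C(=O)O)C=C1CS(=O)(=O)c1ccccc1 | intermediate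
25 | mixed acetic anhydride of the 3-acetoxy seco acid 26 | O=C1O[C@@H](/C=C(/CO[Si](C)(C)C(C)(C)C)[C@@H](OC(C)=O)C[C@H](O[Si](C)(C)C(C)(C)C)/C(C)=C\C(=O)OC(C)=O)C=C1CS(=O)(=O)c1ccccc1 | intermediate
26 | (1S,3S,6S)-3-acetoxy-13-(phenylsulfonyl)-1,15-bis(tert-butyldimethylsilyloxy)-7,8-secogermacra-4Z,7(11),9Z-trien-12,6-olid-8-oic acid | O=C1O[C@@H](/C=C(/CO[Si](C)(C)C(C)(C)C)[C@@H](OC(C)=O)C[C@H](O[Si](C)(C)C(C)(C)C)/C(C)=C\C(=O)O)C=C1CS(=O)(=O)c1ccccc1 | intermediate
27 | Se-phenyl selenoester of 26 | O=C1O[C@@H](/C=C(/CO[Si](C)(C)C(C)(C)C)[C@@H](OC(C)=O)C[C@H](O[Si](C)(C)C(C)(C)C)/C(C)=C\C(=O)[Se]c2ccccc2)C=C1CS(=O)(=O)c1ccccc1 | intermediate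
28 | (1S,3S,6S,7R)-3-acetoxy-8-oxo-1,15-bis(tert-butyldimethylsilyloxy)germacra-4Z,9Z,11(13)-trien-12,6-olide | C=C1C(=O)O[C@H]2/C=C(/CO[Si](C)(C)C(C)(C)C)[C@@H](OC(C)=O)C[C@H](O[Si](C)(C)C(C)(C)C)/C(C)=C\C(=O)[C@H]12 | intermediate
29 | (1S,3S,6S,7S,8R)-3-acetoxy-8-hydroxy-1,15-bis(tert-butyldimethylsilyloxy)germacra-4Z,9Z,11(13)-trien-12,6-olide | C=C1C(=O)O[C@H]2/C=C(/CO[Si](C)(C)C(C)(C)C)[C@@H](OC(C)=O)C[C@H](O[Si](C)(C)C(C)(C)C)/C(C)=C\[C@@H](O)[C@H]12 | intermediate
30 | (Z)-2-methylbut-2-enoic acid (angelic acid) | C/C=C(/C)C(=O)O | starting material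
31 | (Z)-2-methylbut-2-enoic 2,4,6-trichlorobenzoic anhydride | C/C=C(/C)C(=O)OC(=O)c1c(Cl)cc(Cl)cc1Cl | intermediate
32 | (1S,3S,6S,7S,8R)-3-acetoxy-8-angeloyloxy-1,15-bis(tert-butyldimethylsilyloxy)germacra-4Z,9Z,11(13)-trien-12,6-olide | C=C1C(=O)O[C@H]2/C=C(/CO[Si](C)(C)C(C)(C)C)[C@@H](OC(C)=O)C[C@H](O[Si](C)(C)C(C)(C)C)/C(C)=C\[C@@H](OC(=O)/C(C)=C\C)[C@H]12 | intermediate
33 | (1S,3S,6S,7S,8R)-3-acetoxy-8-angeloyloxy-1,15-dihydroxygermacra-4Z,9Z,11(13)-trien-12,6-olide (CNP0153210.4) | C=C1C(=O)O[C@H]2/C=C(/CO)[C@@H](OC(C)=O)C[C@H](O)/C(C)=C\[C@@H](OC(=O)/C(C)=C\C)[C@H]12 | target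

**Totals**
Total step count: 16. Longest linear sequence: 12 (steps 1, 2, 3, 5, 6, 10, 11, 12, 13, 14, 15, 16); steps 4 and 7–9 are side branches.

**Steps most likely to fail, with fallbacks**

Step 13 (radical ring closure). The 10-exo closure may be too slow, may give the cis-fused lactone, or the acyl radical may react through its ketenyl form. Fallback: starting from 27, reduce the selenoester with Bu3SnH/AIBN at 0.1 M (the acyl radical is intercepted by hydride) to the Z-enal F4. Then close the same C7–C8 bond in a polar sense by palladium-catalysed umpolung allylation (Pd(PPh3)4, Et2Zn, THF, high dilution). The electron-poor allyl sulfone is expected to ionise first, although the allylic C3 acetate and the C6 lactone oxygen could compete. The resulting allylzinc adds through C7 to the aldehyde, giving the exo-methylene lactone and the C8 carbinol directly. This comes back to the route at 29.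

Step 10 (ligand-controlled Ni/Cr coupling). The C3 selectivity may be low, since the substrate's own 1,3-anti bias is weak, and the masked acid may interfere. Fallback: starting from 11 and 22, run the coupling without the chiral ligand (same BSA pre-silylation through 23; CrCl2, NiCl2 cat., DMSO) to the C3-epimeric hydroxy acids F1. Oxidise with Dess–Martin periodinane to the enone acid F2, and mask the acid in situ with BSA as its trimethylsilyl ester F3. Reduce the ketone under reagent control with 2-methyl-CBS-oxazaborolidine and catecholborane at −78 °C (alkenyl as the large group, with whichever catalyst enantiomer delivers the drawn C3 configuration). Aqueous work-up returns the route at 24.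

Step 14 (facial selectivity at C8). Hydride may prefer the other face of the macrocyclic enone. Fallback: starting from 28, if the same Luche reduction delivers mainly the 8-epimeric alcohol F5, esterify F5 with 30 under Mitsunobu conditions (PPh3, DIAD, toluene, 0 °C). This inverts C8 and installs the angelate in one operation, and comes back to the route at 32.

**Further compounds**
F1 | step 10 | (1S,3RS,6S)-3-hydroxy-13-(phenylsulfonyl)-1,15-bis(tert-butyldimethylsilyloxy)-7,8-secogermacra-4Z,7(11),9Z-trien-12,6-olid-8-oic acid (C3 epimers) | O=C1O[C@@H](/C=C(/CO[Si](C)(C)C(C)(C)C)C(O)C[C@H](O[Si](C)(C)C(C)(C)C)/C(C)=C\C(=O)O)C=C1CS(=O)(=O)c1ccccc1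
F2 | step 10 | (1S,6S)-3-oxo-13-(phenylsulfonyl)-1,15-bis(tert-butyldimethylsilyloxy)-7,8-secogermacra-4Z,7(11),9Z-trien-12,6-olid-8-oic acid | O=C1O[C@@H](/C=C(/CO[Si](C)(C)C(C)(C)C)C(=O)C[C@H](O[Si](C)(C)C(C)(C)C)/C(C)=C\C(=O)O)C=C1CS(=O)(=O)c1ccccc1
F3 | step 10 | trimethylsilyl ester of F2 | O=C1O[C@@H](/C=C(/CO[Si](C)(C)C(C)(C)C)C(=O)C[C@H](O[Si](C)(C)C(C)(C)C)/C(C)=C\C(=O)O[Si](C)(C)C)C=C1CS(=O)(=O)c1ccccc1
F4 | step 13 | (1S,3S,6S)-3-acetoxy-13-(phenylsulfonyl)-1,15-bis(tert-butyldimethylsilyloxy)-7,8-secogermacra-4Z,7(11),9Z-trien-12,6-olid-8-al | O=C1O[C@@H](/C=C(/CO[Si](C)(C)C(C)(C)C)[C@@H](OC(C)=O)C[C@H](O[Si](C)(C)C(C)(C)C)/C(C)=C\C=O)C=C1CS(=O)(=O)c1ccccc1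
F5 | step 14 | (1S,3S,6S,7S,8S)-3-acetoxy-8-hydroxy-1,15-bis(tert-butyldimethylsilyloxy)germacra-4Z,9Z,11(13)-trien-12,6-olide (8-epimer of 29) | C=C1C(=O)O[C@H]2/C=C(/CO[Si](C)(C)C(C)(C)C)[C@@H](OC(C)=O)C[C@H](O[Si](C)(C)C(C)(C)C)/C(C)=C\[C@H](O)[C@H]12
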